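**Plan**

Numbering of the carotane skeleton: ring B (five-membered) = C1 (quaternary, methyl), C2, C3, C4 (isopropyl carbinol), C5 (fusion CH). Ring A (seven-membered) = C1, C5, C6 (4-hydroxybenzoate), C7, C8 (methyl)=C9, C10 (isovalerate).
Enabling feature: in ring A the C10 carbinol sits on quaternary C1 and is linked through C5 to oxygen-bearing C6, with C8=C9 allylic to C10. The array O–C10–C1–C5–C6(–O) is the retron of a [2,3]-Wittig shift of a cyclic C6–O–C10 bis-allylic ether.
Cuts, in order: the two ester C–O bonds; C6–O and C5–H (back to C5=C6); C1–C10 with C6–O reconnected (key step); C8=C9 (metathesis); O–C10 (allylation); C6–C7 (methallylation); C1–C5 (aldol).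
Forward: ring B comes from ring contraction of (R)-terpinen-4-ol. A dihydropyran is then built on its aldehyde carbon, the sigmatropic shift turns this oxacycle into ring A, and the esters come last.
Stereochemistry: C4 comes from the terpene. A temporary C6 centre is set by a pinene-derived borane and relays to C1 and C10 in the shift. C5 and C6 are set by a hydrosilylation tethered to O4, and the final C6 configuration by Mitsunobu inversion.

Key step: step 7

Assumption: commercial (R)-(−)-terpinen-4-ol is taken as enantiomerically pure. With less pure material, the reagent-controlled step 4 converts the minor C4 enantiomer into a separable diastereomer.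

**Step 1**
Reactants: 1 (R)-(−)-terpinen-4-ol; 2 triethylsilyl trifluoromethanesulfonate
Product: 3 triethyl{[(1R)-4-methyl-1-(propan-2-yl)cyclohex-3-en-1-yl]oxy}silane
Conditions: 2,6-lutidine, CH2Cl2, 0 °C → rt
Reagents that add atoms: triethylsilyl trifluoromethanesulfonate (2), CC[Si](CC)(CC)OS(=O)(=O)C(F)(F)F
Why: Silylation of a hindered tertiary alcohol with a silyl triflate and a non-nucleophilic base is standard, masks O4 for the carbonyl and organolithium steps, and leaves C4 untouched.

**Step 2**
Reactants: 3 silyl ether
Product: 5 (3R)-6-oxo-3-(propan-2-yl)-3-[(triethylsilyl)oxy]heptanal, via secondary ozonide 4 (not isolated)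
Conditions: O3, CH2Cl2, −78 °C; then Me2S, −78 °C → rt
Reagents that add atoms: ozone, [O-][O+]=O
Why: Ozonolysis with reductive work-up cleaves the only alkene, so the methyl-bearing carbon becomes the methyl ketone (future C1) and the vinylic CH becomes the aldehyde (future C6).

**Step 3**
Reactants: 5 keto aldehyde
Product: 7 (5S)-2-methyl-5-(propan-2-yl)-5-[(triethylsilyl)oxy]cyclopent-1-ene-1-carbaldehyde, via aldol adduct 6 (not isolated)
Conditions: piperidine (cat.), AcOH (cat.), toluene, 4 Å MS, 60 °C
Reagents that add atoms: none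
Why: Amine-salt-catalysed intramolecular aldol condensation of a 6-oxoheptanal (5-enolexo closure through the aldehyde enamine) gives the 2-methylcyclopentenecarbaldehyde; geminal substitution at C4 speeds closure, and the buffered medium and weakly basic silyl ether oxygen favour loss of the new C1 hydroxyl over E1cB loss of the C4 silyloxy group.

**Step 4**
Reactants: 7 enal; 8 2-methylallylmagnesium chloride; 9 (+)-B-methoxydiisopinocampheylborane (from (−)-α-pinene)
Product: 12 (1R)-3-methyl-1-{(5S)-2-methyl-5-(propan-2-yl)-5-[(triethylsilyl)oxy]cyclopent-1-en-1-yl}but-3-en-1-ol, via B-methallyl borane 10 (not isolated), via borinate ester 11 (not isolated)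
Conditions: 9 + 8, Et2O, 0 °C → rt; then 7, −78 °C → −20 °C; then NaOH, H2O2, 0 °C → rt
Reagents that add atoms: 2-methylallylmagnesium chloride (8), CC(=C)C[Mg]Cl
Why: Brown asymmetric methallylboration through a chair Zimmerman–Traxler transition state, in which the reagent from (−)-α-pinene adds to the Re face of the aldehyde and sets 6R under reagent control, whatever bias C4 exerts.

**Step 5**
Reactants: 12 homoallylic alcohol; 13 allyl bromide
Product: 14 allyl ether of 12 (6R; O–CH2–CH=CH2 on C6)
Conditions: NaH, Bu4NI (cat.), THF/DMF, 0 °C, with 13 present before the base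
Reagents that add atoms: allyl bromide (13), C=CCBr
Why: Williamson etherification with a reactive allylic halide; keeping the halide present from the start traps the C6 alkoxide before the silyl group can migrate from O4 to O6, and the C6–O bond is not touched.

**Step 6**
Reactants: 14 allyl ether
Product: 15 (2R)-4-methyl-2-{(5S)-2-methyl-5-(propan-2-yl)-5-[(triethylsilyl)oxy]cyclopent-1-en-1-yl}-3,6-dihydro-2H-pyran
Conditions: second-generation Grubbs catalyst RuCl2(=CHPh)(PCy3)(H2IMes) (5 mol %), CH2Cl2, 40 °C
Reagents that add atoms: none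
Why: Ring-closing metathesis of an allyl and a methallyl group to a six-membered ring with a trisubstituted alkene is routine, and the tetrasubstituted cyclopentene alkene is inert to the catalyst.

**Step 7**
Reactants: 15 dihydropyran
Product: 18 (1R,4S,10S)-4-(triethylsilyloxy)carota-5,8-dien-10-ol (C5=C6 and C8=C9; C10–OH trans to the C1 methyl group), via C10 allyllithium 16 (not isolated), via lithium alkoxide 17 (not isolated)
Conditions: s-BuLi, THF, −78 °C → −30 °C; then aq. NH4Cl
Reagents that add atoms: none
Why: Proposed new method: s-BuLi removes a C10 proton (α to oxygen and allylic to C8=C9) to give allyllithium 16, and in the conformer with the cyclopentenyl group pseudo-axial C10 bonds to C1 while the C1=C5 π bond moves to C5=C6 and the C6–O bond breaks, a concerted suprafacial six-electron [2,3]-Wittig shift ending in alkoxide 17. The closest known reaction types are the [2,3]-Wittig rearrangement of open-chain bis-allylic ethers through their α-allyloxy allyl anions and the ring-contracting [2,3]-Wittig shift of macrocyclic allylic ethers; new here are the six-membered ether that carries both termini and the fully substituted alkene terminus. Ring A closes by C1–C10 bond formation in a five-centre envelope (C10, O, C6, C5, C1) bridged by C7–C8=C9, so the transition state resembles an 8-oxabicyclo[3.2.1]octadiene and the seven-membered carbocycle forms as the six-membered oxacycle opens, with C5=C6 necessarily cis in the ring. C1 is set by C6: because C7 must stay cis to C1, the ether oxygen of (6R)-15 can lie over only one face of the cyclopentene, C10 is delivered to that face and the methyl group is pushed to the other (1R), whatever the configuration at C4. C10 is set by the same bridge, since the oxygen spans C6 and C10 on one face of the nascent ring and therefore ends trans to the C1 methyl group (10S). The step needs lithiation at C10 rather than C6, secured by the tertiary C6–H being flanked by the silyl ether and the C1 methyl group, and a [2,3] shift faster than the radical-pair [1,2] and [1,4] shifts, for which the low temperature and the lithium counter-ion in THF are chosen.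

**Step 8**
Reactants: 18 silyl-protected dienol
Product: 19 (1R,4S,10S)-carota-5,8-diene-4,10-diol
Conditions: Bu4NF, THF, rt
Reagents that add atoms: none
Why: Fluoride desilylation is placed before any ester is present, so basic fluoride meets only alcohols and alkenes, and it frees O4 for the tether of step 10.

**Step 9**
Reactants: 19 diol; 20 isovaleric anhydride
Product: 21 (1R,4S,10S)-4-hydroxycarota-5,8-dien-10-yl 3-methylbutanoate
Conditions: DMAP (cat.), pyridine, rt
Reagents that add atoms: isovaleric anhydride (20), CC(C)CC(=O)OC(=O)CC(C)C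
Why: DMAP-catalysed acylation distinguishes the secondary C10 hydroxyl from the tertiary C4 hydroxyl next to the isopropyl group and retains the C10 configuration.

**Step 10**
Reactants: 21 hydroxy ester; 22 chlorodimethylsilane
Product: 24 (1R,4S,5R,6S,10S) tricyclic 1,2-oxasilolane (O4–SiMe2–C6 bridge and H5 on the face of the C1 methyl group; C10 isovalerate and C8=C9 unchanged), via dimethylsilyl ether 23 (not isolated)
Conditions: 22, Et3N, DMAP (cat.), CH2Cl2, 0 °C; filter and change solvent; Karstedt catalyst Pt2[(CH2=CHSiMe2)2O]3 (zerovalent platinum, 1 mol %), toluene, 60 °C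
Reagents that add atoms: chlorodimethylsilane (22), C[SiH](C)Cl
Why: Intramolecular hydrosilylation of an allylic alcohol through its dimethylsilyl ether (Tamao type, 5-endo closure) holds the Si–H bond over the O4 face of C5=C6 only, so platinum adds H to C5 and Si to C6 syn from that face (H5 cis to O4 and to the C1 methyl group), while the untethered C8=C9, which an external borane would attack first, is left alone.

**Step 11**
Reactants: 24 oxasilolane
Product: 25 (1R,4S,5S,6S,10S)-4,6-dihydroxycarot-8-en-10-yl 3-methylbutanoate (6-epi diol; C4–OH, H5, C6–OH and the C1 methyl group on one face)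
Conditions: H2O2 (30 %), KF, KHCO3, THF/MeOH, rt
Reagents that add atoms: hydrogen peroxide, OO
Why: Tamao–Fleming oxidation replaces C6–Si by C6–OH with retention and releases O4, and the mildly basic peroxide leaves the hindered C10 ester and the unactivated alkene intact.

**Step 12**
Reactants: 25 6-epi diol; 26 4-acetoxybenzoic acid
Product: 27 (1R,4S,5S,6R,10S)-4-hydroxy-10-(3-methylbutanoyloxy)carot-8-en-6-yl 4-acetoxybenzoate
Conditions: PPh3, DIAD, toluene, 0 °C → 40 °C
Reagents that add atoms: 4-acetoxybenzoic acid (26), CC(=O)Oc1ccc(cc1)C(=O)O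
Why: Mitsunobu esterification displaces the C6 oxyphosphonium ion by SN2 and inverts C6 to 6R; the tertiary C4 hydroxyl is not activated and cannot reach the rear of C6, and the acetoxy-substituted acid is acidic enough for a hindered secondary alcohol.

**Step 13**
Reactants: 27 acetoxybenzoate
Product: 28 (1R,4S,5S,6R,10S)-4-hydroxy-10-(3-methylbutanoyloxy)carot-8-en-6-yl 4-hydroxybenzoate (CNP0086724.3)
Conditions: pyrrolidine, CH2Cl2, 0 °C → rt
Reagents that add atoms: none
Why: Aminolysis of an aryl acetate works because the phenolic ester is far more electrophilic than the two alkyl esters, so only the acetyl group is removed and no stereocentre is touched.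

**Compound list**

1 | (R)-(−)-terpinen-4-ol | CC1=CC[C@@](O)(C(C)C)CC1 | starting material
2 | triethylsilyl trifluoromethanesulfonate | CC[Si](CC)(CC)OS(=O)(=O)C(F)(F)F | starting material
3 | (R)-terpinen-4-yl triethylsilyl ether | CC1=CC[C@@](O[Si](CC)(CC)CC)(C(C)C)CC1 | intermediate
4 | secondary ozonide of 3 (7,8,9-trioxabicyclo[4.2.1]nonane; ozonide carbons undefined) | CC12CC[C@](O[Si](CC)(CC)CC)(C(C)C)CC(OO1)O2 | intermediate
5 | (3R)-6-oxo-3-(propan-2-yl)-3-[(triethylsilyl)oxy]heptanal | CC(=O)CC[C@](O[Si](CC)(CC)CC)(C(C)C)CC=O | intermediate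
6 | (5S)-2-hydroxy-2-methyl-5-(propan-2-yl)-5-[(triethylsilyl)oxy]cyclopentane-1-carbaldehyde (new centres undefined) | CC1(O)CC[C@](O[Si](CC)(CC)CC)(C(C)C)C1C=O | intermediate
7 | (5S)-2-methyl-5-(propan-2-yl)-5-[(triethylsilyl)oxy]cyclopent-1-ene-1-carbaldehyde | CC1=C(C=O)[C@@](O[Si](CC)(CC)CC)(C(C)C)CC1 | intermediate
8 | 2-methylallylmagnesium chloride | CC(=C)C[Mg]Cl | starting material
9 | (+)-B-methoxydiisopinocampheylborane | COB([C@H]1C[C@H]2C[C@@H]([C@@H]1C)C2(C)C)[C@H]1C[C@H]2C[C@@H]([C@@H]1C)C2(C)C | starting material
10 | B-(2-methylallyl)diisopinocampheylborane | CC(=C)CB([C@H]1C[C@H]2C[C@@H]([C@@H]1C)C2(C)C)[C@H]1C[C@H]2C[C@@H]([C@@H]1C)C2(C)C | intermediate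
11 | diisopinocampheylborinate of 12 | CC1=C([C@H](OB([C@H]2C[C@H]3C[C@@H]([C@@H]2C)C3(C)C)[C@H]2C[C@H]3C[C@@H]([C@@H]2C)C3(C)C)CC(C)=C)[C@@](O[Si](CC)(CC)CC)(C(C)C)CC1 | intermediate
12 | (1R)-3-methyl-1-{(5S)-2-methyl-5-(propan-2-yl)-5-[(triethylsilyl)oxy]cyclopent-1-en-1-yl}but-3-en-1-ol | CC1=C([C@H](O)CC(C)=C)[C@@](O[Si](CC)(CC)CC)(C(C)C)CC1 | intermediate
13 | allyl bromide | C=CCBr | starting material
14 | allyl ether of 12 | CC1=C([C@H](OCC=C)CC(C)=C)[C@@](O[Si](CC)(CC)CC)(C(C)C)CC1 | intermediate
15 | (2R)-4-methyl-2-{(5S)-2-methyl-5-(propan-2-yl)-5-[(triethylsilyl)oxy]cyclopent-1-en-1-yl}-3,6-dihydro-2H-pyran | CC1=C([C@H]2CC(C)=CCO2)[C@@](O[Si](CC)(CC)CC)(C(C)C)CC1 | intermediate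
16 | C10 allyllithium of 15 (C10 configurationally labile) | CC1=C([C@H]2CC(C)=CC([Li])O2)[C@@](O[Si](CC)(CC)CC)(C(C)C)CC1 | intermediate
17 | lithium alkoxide of 18 | CC1=C[C@H](O[Li])[C@]2(C)CC[C@](O[Si](CC)(CC)CC)(C(C)C)C2=CC1 | intermediate
18 | (1R,4S,10S)-4-(triethylsilyloxy)carota-5,8-dien-10-ol | CC1=C[C@H](O)[C@]2(C)CC[C@](O[Si](CC)(CC)CC)(C(C)C)C2=CC1 | intermediate
19 | (1R,4S,10S)-carota-5,8-diene-4,10-diol | CC1=C[C@H](O)[C@]2(C)CC[C@](O)(C(C)C)C2=CC1 | intermediate
20 | isovaleric anhydride | CC(C)CC(=O)OC(=O)CC(C)C | starting material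
21 | (1R,4S,10S)-4-hydroxycarota-5,8-dien-10-yl 3-methylbutanoate | CC1=C[C@H](OC(=O)CC(C)C)[C@]2(C)CC[C@](O)(C(C)C)C2=CC1 | intermediate
22 | chlorodimethylsilane | C[SiH](C)Cl | starting material
23 | O4-dimethylsilyl ether of 21 | CC1=C[C@H](OC(=O)CC(C)C)[C@]2(C)CC[C@](O[SiH](C)C)(C(C)C)C2=CC1 | intermediate
24 | (1R,4S,5R,6S,10S) O4–SiMe2–C6 oxasilolane | CC1=C[C@H](OC(=O)CC(C)C)[C@]2(C)CC[C@@]3(C(C)C)O[Si](C)(C)[C@@H](C1)[C@H]23 | intermediate
25 | (1R,4S,5S,6S,10S)-4,6-dihydroxycarot-8-en-10-yl 3-methylbutanoate | CC1=C[C@H](OC(=O)CC(C)C)[C@]2(C)CC[C@](O)(C(C)C)[C@@H]2[C@@H](O)C1 | intermediate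
26 | 4-acetoxybenzoic acid | CC(=O)Oc1ccc(cc1)C(=O)O | starting material
27 | (1R,4S,5S,6R,10S)-4-hydroxy-10-(3-methylbutanoyloxy)carot-8-en-6-yl 4-acetoxybenzoate | CC1=C[C@H](OC(=O)CC(C)C)[C@]2(C)CC[C@](O)(C(C)C)[C@@H]2[C@H](OC(=O)c2ccc(OC(C)=O)cc2)C1 | intermediate
28 | CNP0086724.3 | CC1=C[C@H](OC(=O)CC(C)C)[C@]2(C)CC[C@](O)(C(C)C)[C@@H]2[C@H](OC(=O)c2ccc(O)cc2)C1 | target

Total step count: 13. Longest linear sequence: 13 (1 → 28; all partners are commercial).

**Steps most likely to fail**

**1. Step 7.** The bridged transition state must place the bulky cyclopentenyl group pseudo-axial and bring C7 close to the C1 methyl group. Homolysis of the C6–O bond in the allyllithium, followed by [1,2] or [1,4] recombination (ring contraction), may therefore outrun the [2,3] shift.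

Fallback, known chemistry, from 14 back to 18: the order of shift and ring closure is reversed.
- The open-chain bis-allylic ether 14 is lithiated at its unsubstituted allyl CH2 (s-BuLi, THF, −78 °C).
- It then undergoes the ordinary acyclic [2,3]-Wittig rearrangement to the trienol (1R,4S,10S,5E)-10-vinyl carbinol F1, which already contains the C1–C10 bond.
- The rotamer that places C7 cis to C1 should be preferred, because the alternative drives C7 into the C4 quaternary centre. The face of C1 again follows from C6.
- Ring-closing metathesis of the vinyl and isopropenyl groups of F1 with the second-generation Grubbs catalyst RuCl2(=CHPh)(PCy3)(H2IMes) then forms C8=C9 and ring A and gives 18.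
- A C10 epimer, if formed, is separated at the stage of F1.

**2. Step 10.** The new oxasilolane is trans-fused to ring B. Silicon–carbon bond formation at platinum may therefore be slow, leaving time for platinum hydride to walk C5=C6 into conjugation with C8=C9.

Fallback from 21 back to 25: untethered hydroboration.
- BH3·THF is used at 0 °C, with the first equivalent taken up by the C4 hydroxyl, followed by NaBO3.
- Boron should go to C6 and hydrogen to C5 from the face carrying the C1 methyl group and the small O–B group, away from the isopropyl group and C10.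
- C8=C9 is slowed only by its allylic acyloxy group, so the reaction is stopped early and 21 is recycled.
- This detour passes through no new isolable compound (entry F0).

**3. Step 12.** The carboxylate must reach C6 from the face that carries C4 and its isopropyl group. Elimination of the oxyphosphonium ion, or no reaction at all, may win over substitution.

Fallback from 25 back to 27: inversion by oxidation and directed reduction.
- Dess–Martin periodinane with NaHCO3 gives the β-hydroxy ketone (1R,4S,5R,10S)-4-hydroxy-6-oxocarot-8-en-10-yl 3-methylbutanoate F2, kept neutral to avoid enolisation at C5 or C7.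
- Me4NBH(OAc)3 in MeCN/AcOH at −20 °C (Evans–Saksena reduction) binds to O4 and delivers hydride to C6 from the O4 face, giving the (6R)-diol (1R,4S,5S,6R,10S)-4,6-dihydroxycarot-8-en-10-yl 3-methylbutanoate F3.
- Steglich-type acylation of the secondary hydroxyl with 26 (EDC·HCl, DMAP, CH2Cl2) gives 27 with retention.

**Further compounds**

F1 | step 7 | (1R,4S,10S,5E)-trienol: 1-[(1R,3S,2E)-1-methyl-2-(3-methylbut-3-en-1-ylidene)-3-(propan-2-yl)-3-(triethylsilyloxy)cyclopentyl]prop-2-en-1-ol, carbinol centre S | C=C[C@H](O)[C@]1(C)CC[C@](O[Si](CC)(CC)CC)(C(C)C)/C1=C/CC(C)=C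
F0 | step 10 | none | none
F2 | step 12 | (1R,4S,5R,10S)-4-hydroxy-6-oxocarot-8-en-10-yl 3-methylbutanoate | CC1=C[C@H](OC(=O)CC(C)C)[C@]2(C)CC[C@](O)(C(C)C)[C@@H]2C(=O)C1
F3 | step 12 | (1R,4S,5S,6R,10S)-4,6-dihydroxycarot-8-en-10-yl 3-methylbutanoate | CC1=C[C@H](OC(=O)CC(C)C)[C@]2(C)CC[C@](O)(C(C)C)[C@@H]2[C@H](O)C1
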